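The constants of this flask are hidden, so the examination starts from the readings.

common to all: free monomer 10 mM
- green: initiator 28 µM; run made earlier
- blue: initiator 44 µM; run made earlier
- flask: initiator 20 µM; time 30 h

| run | time / h | monomer in chains / % | free monomer / % |
|---|---|---|---|
| green | 5.00 | 7.4 | 96.1 |
| green | 10.0 | 11.1 | 88.2 |
| green | 15.0 | 17.3 | 84.3 |
| green | 20.0 | 20.9 | 79.2 |
| green | 25.0 | 24.4 | 75.7 |
| green | 30.0 | 27.6 | 70.1 |
| green | 40.0 | 35.6 | 65.7 |
| blue | 2.00 | 3.8 | 96.5 |
| blue | 6.00 | 8.9 | 89.8 |
| blue | 10.0 | 14.5 | 86.7 |
| blue | 15.0 | 21.5 | 81.1 |
| blue | 20.0 | 26.3 | 74.2 |
| blue | 30.0 | 35.6 | 64.7 |
| blue | 40.0 | 42.7 | 58.1 |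

(scatter of a reading: 1 percentage point)

1. whether the average number of monomer units in a chain (living and dead chains, two that joined counted as one) reaches 1000 by 30 h (no / yes)
2. average number of monomer units in a chain (living and dead chains, two that joined counted as one) at 30 h

- the average divides the monomer in chains by the number of chains, living and dead together; two radicals that join make one chain
- what was read earlier has a scatter of 1 percentage point, one standard deviation
- on the list of suspects stand: initiator -> 2 initiating radical; free monomer + initiating radical -> growing radical + monomer in chains; free monomer + growing radical -> monomer in chains + growing radical; 2 growing radical -> dead chain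
- the earlier runs do not show the number of chains; that part of a forecast is a guess

"No constants. What can you use?" The fraction of free monomer left, not the fraction made: on the suspected steps, growing radicals consume free monomer pseudo-first-order, so minus its logarithm sums radical exposure.

"Why compare at 30 h?" Green and blue were both read then. If initiator falls first-order, each flask keeps the same share of its charge at that time, and with growing radicals ending in pairs, their level follows the root of the initiator charge.

"Does that hold?" Scaled by that root to the flask's 20 µM, green gives 0.300 and blue 0.294, which agree. Their mean is 0.297, the loss index: minus the logarithm of the free fraction left at a fixed time, for a fixed free monomer charge, scaled to one initiator charge by the root of the charge ratio.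

"So this flask?" I expect 74.3% of the free monomer left, which puts 2.57 mM in chains.

"And the weak spot?" The chains, which the runs do not show. An average of 1000 asks for 2.57 µM of chains, or 12.8% of the initiator charge if each initiator lost makes one chain. My guess is that more decays, so I say no, and I commit to no length.

The forecast says no, with 410, between 230 and 850: “The chain count is a guess.”

    initiator → 2 initiating radical (k = 4.60 × 10⁻⁶ /s)
    free monomer + initiating radical → growing radical + monomer in chains (k = 1.20 × 10⁵ /M/s)
    free monomer + growing radical → monomer in chains + growing radical, rate k3*[growing radical]*[free monomer] (k = 980 /M/s)
    2 growing radical → dead chain (k = 1.00 × 10⁷ /M/s)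

The flask gives no and an average of 318, so the forecast's length stands 1.29 times too high, and the flask keeps 75% of its free monomer against the index's 74.3%. In this flask, the rate at which free monomer adds to growing radicals, over the rate at which it adds to initiating radicals, is 160 at 13.0 h and 160 at 30.0 h. For the neighbour charged with 0.012 mM of initiator, the index gives 79.4% left. That neighbour holds 80.2% of its free monomer, with an average of 422.

(The runs are calculated with made-up constants.)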